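Remark on the chemistry: read from the SMILES, the lactone carbon C3 is S and the acetoxy carbon C10' is R. Phthalide atoms are numbered C1 (carbonyl), O2, C3, C3a, C4 to C7, C7a; the side chain is C1' to C14' outward from C3.

## Structural features

The target is a 3-substituted phthalide: a benzene ring (C3a, C4–C7, C7a) fused to a five-membered lactone (C1, O2, C3), with methoxy groups at C5 and C7, which are para and ortho to C7a and both meta to C3a. C3 (S) is at once benzylic, carbinolic and part of the lactone ring, and carries an unbranched C14 chain. The chain runs through nine methylene groups (C1'–C9') to the acetoxy carbon C10' (R), then two methylene groups and a methyl ketone (C13'), so acetate and ketone stand in a 1,4-relationship (a masked γ-hydroxy ketone). The two stereocentres are ten bonds apart, have no neighbouring stereocentre and cannot control each other, so each must come from a reagent or from the chiral pool. Fragile groups are the secondary acetate (lost to base or nucleophiles, after which the γ-hydroxy ketone would close to a lactol), the enolisable methyl ketone, the lactone and, under strong base, the benzylic C3–H. The real difficulty is the 1,2,3,5-tetrasubstituted benzene ring with two adjacent carbon substituents, of which the one at C3a is meta to both methoxy groups and cannot be placed by electrophilic substitution, together with the C3 stereocentre next to this crowded ring. The key step exploits that C1–C7a–C3a–C3 is the carbon pattern of a 4-hydroxy-2-ynoate and that C4–C7 with their two oxygen atoms are a 1,3-dimethoxy diene, so the benzene ring itself can be the last thing made.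

## Logic of the disconnections

18 ⇒ 14 + 2 (key). In one sentence: the route is an Alder–Rickert benzannulation of open-chain 14 with 2 as the last step. The bonds cut are the ring bonds C3a–C4 and C7–C7a and the lactone bond C1–O2. C4–C7 go back into a cyclohexadiene (15, formed from 2) whose extra two-carbon bridge leaves as ethylene from 16; C1, C7a, C3a and C3 go back into the ynoate of 14, with 17 as the ring-open ester. The cut removes the arene, its substitution pattern and the lactone together, and turns the benzylic stereocentre into a propargylic one, for which catalyst-controlled methods exist. The gain is an acyclic chain with two independent carbinol centres plus a diene one step from 1. The forward step must join the ester-bearing alkyne carbon to the methoxy-bearing diene terminus, must let ethylene loss and lactonisation follow in the same flask, and must leave the C3 configuration, the acetate and the ketone untouched at high temperature.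

14 ⇒ 11 + 12. The bond cut is C3–C4 of 14 (sp–sp3), the later C3–C3a bond of 18. Cutting here makes the carbinol stereocentre in the same event as the C–C bond, under catalyst control. The gain is a commercial three-carbon piece (12) and an aldehyde (11) with one stereocentre. The forward step needs alkynyl delivery to the Re face of an unbranched aliphatic aldehyde, and addition to the aldehyde only, not to the methyl ketone or the acetate.

11 ⇒ 10 ⇒ 9. Both carbonyl groups of 11 (C3 aldehyde and C13' ketone of the later target) are traced back to C=CH2 groups, and the acetate to the free alcohol. 9 then has no electrophilic group and can be built with Grignard reagents. The forward step must cleave a vinyl and an isopropenyl group in one operation with reductive work-up, without harming the acetate.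

9 ⇒ 7 + 8. The bond cut is C3–C4 of 9 (C11'–C12' of the target). Opening an epoxide at its CH2 carbon forms the carbinol without touching the stereocentre. 8 is a commercial four-carbon reagent whose isopropenyl group is the latent acetyl group. The forward step must attack only the terminal epoxide carbon.

7 ⇒ 6 ⇒ 3 + 4. The bonds cut are the epoxide C–O bond made from the chlorohydrin and C3–C4 of 6 (C8'–C9' of the target). 4 supplies C9'–C11' with the C10' stereocentre from the chiral pool and is alkylated at both ends in turn; 3 supplies C3 and C1'–C8' with the alkene as latent aldehyde. The forward step must open the oxirane CH2 and not displace chloride, since direct displacement would lead to the enantiomer of 7.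

2 ⇒ 1. Two hydrogen atoms are removed in the retrosynthetic sense; the forward step is a dissolving-metal reduction of a cheap arene, which must stop at the dihydro stage.

## Other disconnections considered

Alternative 1: the first plan that comes to mind keeps a bought benzene ring and cuts C3–H. The keto ester A1, methyl 2-[(11R)-11-acetoxy-14-oxopentadecanoyl]-4,6-dimethoxybenzoate, would be reduced enantioselectively at the aryl ketone (transfer hydrogenation with RuCl[(S,S)-TsDPEN](p-cymene), or an oxazaborolidine–borane reduction), and the new alkoxide would close onto the ester. The chosen plan is preferred on three grounds. The acyl group of A1 sits meta to both methoxy groups, so it cannot be introduced by electrophilic substitution; A1 has to come from a pre-halogenated arene such as methyl 2-bromo-4,6-dimethoxybenzoate A2, itself several steps from a commercial bromoarene. Joining A2 to the chain needs aryl-metal chemistry, which the chain ketone and acetate tolerate only with protection. The reduction would have to distinguish the twisted, ortho-substituted aryl ketone from the C13' methyl ketone. The step count would be clearly higher.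

Alternative 2: cut the chain at C2'–C3' and join two halves by cross-metathesis. (S)-5,7-Dimethoxy-3-(prop-2-en-1-yl)isobenzofuran-1(3H)-one A3 and (R)-2-oxotridec-12-en-5-yl acetate A4 would be coupled with the second-generation Grubbs catalyst to the alkene A5, (3S)-3-[(10R)-10-acetoxy-13-oxotetradec-2-en-1-yl]-5,7-dimethoxyisobenzofuran-1(3H)-one, which would then be hydrogenated. This cut only moves the problem: A3 still needs the arene-first, enantioselective construction of the phthalide. Two unhindered terminal alkenes have no built-in preference for the cross product over the homodimers. Ruthenium hydride species could move the allyl double bond of A3 into conjugation with the lactone and endanger C3. An extra hydrogenation and two separate fragment syntheses make the plan longer.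

Alternative 3: cut C1–O2 and C3–H together by an enantioselective intramolecular ketone hydroacylation. The keto aldehyde A6, (R)-15-(2-formyl-3,5-dimethoxyphenyl)-2,15-dioxopentadecan-5-yl acetate, would be treated with a cationic monovalent rhodium catalyst made from [Rh(cod)Cl]2, AgBF4 and a chiral bisphosphine such as DTBM-SEGPHOS. The step is atom-economical and sets C3 while closing the lactone. Against it, A6 carries an aldehyde squeezed between a methoxy group and the acyl group, so it is harder to reach than A1, and the hindered acylrhodium hydride should be prone to decarbonylation. The arene substitution problem is left exactly where it was, whereas the chosen key step removes it.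

Key step: step 8

## Route

Step 1
Reactants: 1 1,3-dimethoxybenzene
Product: 2 1,5-dimethoxycyclohexa-1,4-diene
Conditions: Li, NH3 (l), THF, t-BuOH, −78 → −33 °C
Reagents that add atoms: none
Why: Birch reduction; the donor-substituted arene gives the unconjugated 2,5-dihydro product with both methoxy groups on the remaining double bonds, and t-BuOH as proton source prevents over-reduction; no stereocentre is formed.

Step 2
Reactants: 3 10-bromodec-1-ene; 4 (R)-epichlorohydrin
Product: 6 (R)-1-chlorotridec-12-en-2-ol, via dec-9-enylmagnesium bromide 5 (not isolated)
Conditions: Mg, THF, rt → 40 °C; then CuI (10 mol%), 4, THF, −40 → −20 °C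
Reagents that add atoms: none
Why: Copper-catalysed Grignard opening of an epoxide by SN2 attack at the unsubstituted oxirane carbon; the C–O bond at the stereocentre is not touched, so the R configuration of 4 is carried into 6, and at low temperature the primary chloride is not displaced.

Step 3
Reactants: 6 (R)-1-chlorotridec-12-en-2-ol
Product: 7 (R)-2-(undec-10-en-1-yl)oxirane
Conditions: NaOH (powdered), Et2O, rt
Reagents that add atoms: none
Why: Intramolecular Williamson etherification (3-exo-tet) of the chlorohydrin; the alkoxide displaces the primary chloride, the stereocentre is not involved and stays R.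

Step 4
Reactants: 7 (R)-2-(undec-10-en-1-yl)oxirane; 8 2-methylallylmagnesium chloride (commercial THF solution)
Product: 9 (R)-2-methylhexadeca-1,15-dien-5-ol
Conditions: 8 (1.5 equiv), CuI (10 mol%), THF, −40 → 0 °C
Reagents that add atoms: none
Why: Copper-catalysed opening of a terminal epoxide by an allylic Grignard reagent at the CH2 carbon; allylic transposition is degenerate for the 2-methylallyl group, and the stereocentre keeps its C–O bond and remains R.

Step 5
Reactants: 9 (R)-2-methylhexadeca-1,15-dien-5-ol
Product: 10 (R)-2-methylhexadeca-1,15-dien-5-yl acetate
Conditions: Ac2O, pyridine, DMAP (5 mol%), CH2Cl2, 0 °C → rt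
Reagents that add atoms: acetic anhydride, CC(=O)OC(C)=O
Why: DMAP-catalysed acylation of a secondary alcohol; no bond to the stereocentre is broken.

Step 6
Reactants: 10 (R)-2-methylhexadeca-1,15-dien-5-yl acetate
Product: 11 (R)-2,15-dioxopentadecan-5-yl acetate
Conditions: O3, CH2Cl2, −78 °C; then PPh3, −78 °C → rt
Reagents that add atoms: ozone, [O-][O+]=O
Why: Ozonolysis with reductive work-up; the vinyl group should give the aldehyde and the isopropenyl group the methyl ketone in one operation, each with loss of formaldehyde, while the acetate and the stereocentre are untouched.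

Step 7
Reactants: 11 (R)-2,15-dioxopentadecan-5-yl acetate; 12 methyl propiolate
Product: 14 methyl (4S,14R)-14-acetoxy-4-hydroxy-17-oxooctadec-2-ynoate, via ethyl(3-methoxy-3-oxoprop-1-ynyl)zinc 13 (not isolated)
Conditions: 12 (4 equiv), ZnEt2 (4 equiv), (R)-BINOL (40 mol%), HMPA (2 equiv), CH2Cl2, rt, 16 h; Ti(OiPr)4 (50 mol%), 1 h; then 11, rt
Reagents that add atoms: none
Why: Catalytic enantioselective alkynylzinc addition to an aldehyde promoted by a BINOL–titanium complex; the (R)-BINOL–Ti(OiPr)4 complex is expected to deliver 13 to the Re face of the aldehyde, as in the related dialkylzinc additions, which gives the 4S carbinol (alkynyl ranks above alkyl). The distant R centre cannot interfere (reagent control), and the organozinc should not add to the methyl ketone or the acetate.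

Step 8
Reactants: 14 methyl (4S,14R)-14-acetoxy-4-hydroxy-17-oxooctadec-2-ynoate; 2 1,5-dimethoxycyclohexa-1,4-diene
Product: 18 (3S)-3-[(10R)-10-acetoxy-13-oxotetradecyl]-5,7-dimethoxyisobenzofuran-1(3H)-one (target), via 1,3-dimethoxycyclohexa-1,3-diene 15 (not isolated), via bicyclo[2.2.2]octadiene cycloadduct 16 (not isolated), via methyl hydroxyalkyl dimethoxybenzoate 17 (not isolated)
Conditions: 2 (5 equiv), dichloromaleic anhydride (2 mol%), neat, sealed tube, argon, 110 °C, 1 h; then 14, 180 °C, 24 h; then 1 M HCl, THF, rt
Reagents that add atoms: none
Why: Alder–Rickert reaction: the catalytic dichloromaleic anhydride moves one double bond of 2 into conjugation to give 15, in which both methoxy groups (C1, C3) raise the HOMO coefficient at the unsubstituted terminus C4. In a normal-demand [4+2] cycloaddition C4 of 15 bonds to the β-carbon of the ynoate 14 (the carbinol-bearing carbon, larger LUMO coefficient) and the methoxy-bearing C1 to the α-carbon, giving 16 as a mixture of bridgehead isomers that is of no consequence. Retro-[4+2] of 16 expels the two-carbon bridge as ethylene; gain of aromaticity and loss of a gas make this irreversible and give 17, whose ester is flanked by a methoxy group and by the carbinol side chain. The hydroxyl of 17 then attacks the neighbouring ester with loss of methanol, and the acid treatment completes this and hydrolyses the surplus enol ether for easy removal. Ring closures: the benzene ring by intermolecular cycloaddition and cycloreversion (new bonds C3a–C4 and C7–C7a), the lactone by 5-exo-trig acyl substitution (O2–C1). No new stereocentre survives: the bridgeheads of 16 vanish on aromatisation, C3 and C10' come in from 14, no bond to either is made or broken, and the medium is not basic, so the propargylic and later benzylic C–H should not epimerise. The selectivity needed is regiochemical (5,7- and not 4,6-dimethoxy) and is secured by the matched polarisation of diene and ynoate; only the ynoate is a dienophile, and ketone and acetate are inert to neutral heat. The closest known reaction type is the Alder–Rickert synthesis of 2,4-dialkoxybenzoates and of phthalides from alkoxycyclohexadienes and acetylenic esters.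

## Compound list

1 | 1,3-dimethoxybenzene | COc1cccc(OC)c1 | starting material
2 | 1,5-dimethoxycyclohexa-1,4-diene | COC1=CCC=C(OC)C1 | intermediate
3 | 10-bromodec-1-ene | C=CCCCCCCCCBr | starting material
4 | (R)-epichlorohydrin | ClC[C@H]1CO1 | starting material
5 | dec-9-en-1-ylmagnesium bromide | C=CCCCCCCCC[Mg]Br | intermediate
6 | (R)-1-chlorotridec-12-en-2-ol | C=CCCCCCCCCC[C@@H](O)CCl | intermediate
7 | (R)-2-(undec-10-en-1-yl)oxirane | C=CCCCCCCCCC[C@@H]1CO1 | intermediate
8 | 2-methylallylmagnesium chloride | CC(=C)C[Mg]Cl | starting material
9 | (R)-2-methylhexadeca-1,15-dien-5-ol | C=CCCCCCCCCC[C@H](CCC(C)=C)O | intermediate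
10 | (R)-2-methylhexadeca-1,15-dien-5-yl acetate | C=CCCCCCCCCC[C@H](CCC(C)=C)OC(C)=O | intermediate
11 | (R)-2,15-dioxopentadecan-5-yl acetate | O=CCCCCCCCCC[C@H](CCC(C)=O)OC(C)=O | intermediate
12 | methyl propiolate | C#CC(=O)OC | starting material
13 | ethyl(3-methoxy-3-oxoprop-1-yn-1-yl)zinc | CC[Zn]C#CC(=O)OC | intermediate
14 | methyl (4S,14R)-14-acetoxy-4-hydroxy-17-oxooctadec-2-ynoate | COC(=O)C#C[C@@H](O)CCCCCCCCC[C@H](CCC(C)=O)OC(C)=O | intermediate
15 | 1,3-dimethoxycyclohexa-1,3-diene | COC1=CC(OC)=CCC1 | intermediate
16 | methyl 3-[(1S,11R)-11-acetoxy-1-hydroxy-14-oxopentadecyl]-1,5-dimethoxybicyclo[2.2.2]octa-2,5-diene-2-carboxylate (both bridgehead isomers) | COC(=O)C1=C([C@@H](O)CCCCCCCCC[C@H](CCC(C)=O)OC(C)=O)C2CCC1(OC)C=C2OC | intermediate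
17 | methyl 2-[(1S,11R)-11-acetoxy-1-hydroxy-14-oxopentadecyl]-4,6-dimethoxybenzoate | COC(=O)c1c(OC)cc(OC)cc1[C@@H](O)CCCCCCCCC[C@H](CCC(C)=O)OC(C)=O | intermediate
18 | (3S)-3-[(10R)-10-acetoxy-13-oxotetradecyl]-5,7-dimethoxyisobenzofuran-1(3H)-one | COc1cc(OC)c2c(c1)[C@H](CCCCCCCCC[C@H](CCC(C)=O)OC(C)=O)OC2=O | target

## Step count and least certain steps

Total step count: 8. Longest linear sequence: 7 steps (steps 2 to 8, from 3 and 4 to 18); step 1 is a one-step side branch.

Step 8 (key step). What may go wrong: the cycloaddition onto a disubstituted, only moderately activated alkyne may be slower than consumption of the diene (loss of methanol to an anisole, oligomerisation), and the free carbinol may add to the enol ether under the trace acid. Prolonged heating could also isomerise the γ-hydroxy ynoate and erode the C3 configuration. Fallback: give up the benzannulation and build on a bought arene, setting out from 11 and coming back at 18.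
- 3,5-Dimethoxyphenylmagnesium bromide F1 (from commercial 1-bromo-3,5-dimethoxybenzene and Mg, THF) is added to the aldehyde of 11 at −78 °C. This gives the benzylic alcohol (5R)-15-(3,5-dimethoxyphenyl)-15-hydroxy-2-oxopentadecan-5-yl acetate F2 as a mixture of C15 epimers.
- Dess–Martin periodinane oxidises F2 to the aryl ketone (R)-15-(3,5-dimethoxyphenyl)-2,15-dioxopentadecan-5-yl acetate F3.
- Asymmetric transfer hydrogenation with RuCl[(S,S)-TsDPEN](p-cymene) in HCO2H/Et3N, which reduces aryl ketones much faster than dialkyl ketones, should give the 15S alcohol (5R,15S)-15-(3,5-dimethoxyphenyl)-15-hydroxy-2-oxopentadecan-5-yl acetate F4.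
- NBS in MeCN at 0 °C should brominate the ring position between the carbinol chain and a methoxy group (para to the other methoxy group), giving (5R,15S)-15-(2-bromo-3,5-dimethoxyphenyl)-15-hydroxy-2-oxopentadecan-5-yl acetate F5.
- Carbonylative lactonisation (Pd(OAc)2, Xantphos, CO, Et3N, toluene, 100 °C) closes the lactone to 18.

Step 7. What may go wrong: insufficient enantioface discrimination with an unbranched aliphatic aldehyde, and competing ethyl transfer from ZnEt2. The sense and level of induction would be checked by Mosher ester analysis. Fallback: set the centre by reduction instead of addition, setting out from 11 and coming back at 14.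
- 12 is deprotonated with LiHMDS (THF, −78 °C) and added to the aldehyde of 11 without stereocontrol. This gives methyl (14R)-14-acetoxy-4-hydroxy-17-oxooctadec-2-ynoate F6 as a mixture of C4 epimers.
- Dess–Martin periodinane oxidises F6 to the ynone methyl (R)-14-acetoxy-4,17-dioxooctadec-2-ynoate F7.
- Midland reduction with S-Alpine-Borane (B-isopinocampheyl-9-BBN from (−)-α-pinene, THF, rt), which reduces alkynyl ketones but leaves the dialkyl ketone alone, should convert both epimers' common ketone into the 4S alcohol 14.

Step 6. What may go wrong: the two alkenes are cleaved at different rates, so incomplete cleavage of one, or over-oxidation of the aldehyde once formed, can lower the yield. Fallback: introduce the ketone as such and cleave only one alkene by another method, setting out from 7 and coming back at 11.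
- The azaenolate of acetone N,N-dimethylhydrazone (n-BuLi, THF, −78 → 0 °C) opens 7 at its CH2 carbon to give (R)-2-(2,2-dimethylhydrazinylidene)hexadec-15-en-5-ol F8.
- Two-phase hydrolysis (aqueous CuCl2 or oxalic acid, Et2O) frees (R)-5-hydroxyhexadec-15-en-2-one F9.
- Ac2O, pyridine and DMAP give (R)-2-oxohexadec-15-en-5-yl acetate F10.
- Lemieux–Johnson cleavage of the single terminal alkene (OsO4 cat., NaIO4, 2,6-lutidine, dioxane–water) gives 11.

## Further compounds

F1 | step 8 | 3,5-dimethoxyphenylmagnesium bromide | COc1cc(OC)cc([Mg]Br)c1
F2 | step 8 | (5R)-15-(3,5-dimethoxyphenyl)-15-hydroxy-2-oxopentadecan-5-yl acetate (mixture of C15 epimers) | COc1cc(OC)cc(c1)C(O)CCCCCCCCC[C@H](CCC(C)=O)OC(C)=O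
F3 | step 8 | (R)-15-(3,5-dimethoxyphenyl)-2,15-dioxopentadecan-5-yl acetate | COc1cc(OC)cc(c1)C(=O)CCCCCCCCC[C@H](CCC(C)=O)OC(C)=O
F4 | step 8 | (5R,15S)-15-(3,5-dimethoxyphenyl)-15-hydroxy-2-oxopentadecan-5-yl acetate | COc1cc(OC)cc(c1)[C@H](CCCCCCCCC[C@H](CCC(C)=O)OC(C)=O)O
F5 | step 8 | (5R,15S)-15-(2-bromo-3,5-dimethoxyphenyl)-15-hydroxy-2-oxopentadecan-5-yl acetate | COc1cc(OC)c(Br)c(c1)[C@H](CCCCCCCCC[C@H](CCC(C)=O)OC(C)=O)O
F6 | step 7 | methyl (14R)-14-acetoxy-4-hydroxy-17-oxooctadec-2-ynoate (mixture of C4 epimers) | COC(=O)C#CC(O)CCCCCCCCC[C@H](CCC(C)=O)OC(C)=O
F7 | step 7 | methyl (R)-14-acetoxy-4,17-dioxooctadec-2-ynoate | COC(=O)C#CC(=O)CCCCCCCCC[C@H](CCC(C)=O)OC(C)=O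
F8 | step 6 | (R)-2-(2,2-dimethylhydrazinylidene)hexadec-15-en-5-ol | C=CCCCCCCCCC[C@H](CCC(C)=NN(C)C)O
F9 | step 6 | (R)-5-hydroxyhexadec-15-en-2-one | C=CCCCCCCCCC[C@H](CCC(C)=O)O
F10 | step 6 | (R)-2-oxohexadec-15-en-5-yl acetate | C=CCCCCCCCCC[C@H](CCC(C)=O)OC(C)=O
A1 | alternative 1 | methyl 2-[(11R)-11-acetoxy-14-oxopentadecanoyl]-4,6-dimethoxybenzoate | COC(=O)c1c(OC)cc(OC)cc1C(=O)CCCCCCCCC[C@H](CCC(C)=O)OC(C)=O
A2 | alternative 1 | methyl 2-bromo-4,6-dimethoxybenzoate | COC(=O)c1c(Br)cc(OC)cc1OC
A3 | alternative 2 | (S)-5,7-dimethoxy-3-(prop-2-en-1-yl)isobenzofuran-1(3H)-one | COc1cc(OC)c2c(c1)[C@H](CC=C)OC2=O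
A4 | alternative 2 | (R)-2-oxotridec-12-en-5-yl acetate | C=CCCCCCC[C@H](CCC(C)=O)OC(C)=O
A5 | alternative 2 | (3S)-3-[(10R)-10-acetoxy-13-oxotetradec-2-en-1-yl]-5,7-dimethoxyisobenzofuran-1(3H)-one | COc1cc(OC)c2c(c1)[C@H](CC=CCCCCCC[C@H](CCC(C)=O)OC(C)=O)OC2=O
A6 | alternative 3 | (R)-15-(2-formyl-3,5-dimethoxyphenyl)-2,15-dioxopentadecan-5-yl acetate | COc1cc(OC)c(C=O)c(c1)C(=O)CCCCCCCCC[C@H](CCC(C)=O)OC(C)=O
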